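Ring A is read as an aromatized 5-substituted cyclohexane-1,3-dione: its oxygens sit on C1 (OMe) and C3 (OH) and the CH2CH2 bridge to ring B on C5. All six ring-A carbons are therefore assembled in one operation from dimethyl malonate and a methyl enone that already carries benzyl-protected ring B, (E)-6-aryl-hex-3-en-2-one 9: conjugate addition forms C5–C6 and Claisen closure by the methyl ketone forms C1–C2. The ring is kept non-aromatic so that its mono-methyl enol ether fixes OMe against OH and an α′-aldol/isoaromatization places the C4 benzyl group; the C6 benzyl group follows by para-bromination, lithiation and aldehyde addition, and one hydrogenolysis finishes.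

Key step: step 6

Remark on the chemistry: the target has no stereocentre and no stereogenic double bond, so it is achiral and no enantiocontrol is needed. Stereocentres in 4, 11–13, 15, 17–19 and 24 are carried as racemates or diastereomer mixtures and are all erased by the last step. "Ar" denotes 2-(benzyloxy)-5-[4-(benzyloxy)benzyl]phenyl (protected ring B) throughout.

Step 1
Reactants: 1 4-hydroxy-3-iodobenzaldehyde
Product: 2 4-(benzyloxy)-3-iodobenzaldehyde
Conditions: BnBr, K2CO3, DMF, rt
Reagents that add atoms: benzyl bromide, BrCc1ccccc1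
Why: Williamson etherification of the acidic phenol with a benzylic halide is routine, and the benzyl ether should survive every basic, organometallic and mildly acidic step up to the final hydrogenolysis.

Step 2
Reactants: 2 4-(benzyloxy)-3-iodobenzaldehyde; 3 4-(benzyloxy)phenylmagnesium bromide
Product: 4 [4-(benzyloxy)-3-iodophenyl][4-(benzyloxy)phenyl]methanol (racemic)
Conditions: THF, −40 → 0 °C; aq. NH4Cl
Reagents that add atoms: none
Why: Grignard 1,2-addition to the aldehyde should be much faster at low temperature than iodine–magnesium exchange with an aryl Grignard reagent, so the iodide is kept; the carbinol centre is racemic and is removed in step 3.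

Step 3
Reactants: 4 [4-(benzyloxy)-3-iodophenyl][4-(benzyloxy)phenyl]methanol
Product: 5 1-(benzyloxy)-4-[4-(benzyloxy)benzyl]-2-iodobenzene
Conditions: Et3SiH, TFA, CH2Cl2, 0 °C
Reagents that add atoms: none
Why: Ionic hydrogenation: the bis(4-alkoxyphenyl)methyl cation forms readily in TFA and is trapped by silane hydride, while the aryl iodide and the benzyl ethers should be inert at 0 °C.

Step 4
Reactants: 5 1-(benzyloxy)-4-[4-(benzyloxy)benzyl]-2-iodobenzene; 6 allyl alcohol
Product: 7 3-Ar-propanal, i.e. 3-{2-(benzyloxy)-5-[4-(benzyloxy)benzyl]phenyl}propanal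
Conditions: Pd(OAc)2 (cat.), Bu4NCl, NaHCO3, DMF, 45 °C
Reagents that add atoms: none
Why: Heck arylation of allyl alcohol under Jeffery conditions should place the aryl group on the terminal carbon, and β-hydride elimination towards the carbinol carbon gives an enol that tautomerizes to the saturated aldehyde.

Step 5
Reactants: 7 3-Ar-propanal; 8 1-(triphenylphosphoranylidene)propan-2-one
Product: 9 (E)-6-{2-(benzyloxy)-5-[4-(benzyloxy)benzyl]phenyl}hex-3-en-2-one
Conditions: toluene, 80 °C
Reagents that add atoms: none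
Why: Wittig olefination of an unhindered aliphatic aldehyde with a stabilized acyl ylide should give the E-enone selectively.

Step 6
Reactants: 9 (E)-6-Ar-hex-3-en-2-one; 10 dimethyl malonate
Product: 12 methyl 6-(2-Ar-ethyl)-2,4-dioxocyclohexane-1-carboxylate, via keto diester 11 (not isolated)
Conditions: NaOMe, MeOH/THF, 65 °C; then cold 1 M HCl
Reagents that add atoms: none
Why: Sodium dimethyl malonate adds reversibly in 1,4-fashion to the β-alkyl enone to give keto diester 11 (bond C5–C6), after which methoxide equilibrates the ketone enolates and the one on the methyl side attacks a malonate ester carbonyl and expels methoxide (bond C1–C2). The closest known reaction type is the classical Michael–Claisen annulation of alkylidene acetones with malonates that leads to 5-alkylcyclohexane-1,3-diones and 5-alkylresorcinols. The one ring closes in a 6-(enolexo)-exo-trig mode, whereas the enolate on the internal CH2 could only form a four-membered ring and is unproductive. The two new stereocentres (the ester-bearing carbon and C5, expected mainly trans under equilibration) are not controlled and need not be, since the first is lost on decarboxylation and the second on aromatization. The step needs 1,4- over 1,2-addition, which the soft and reversibly adding malonate anion secures, and closure by the methyl ketone, which ring size secures; irreversible deprotonation of the acidic cyclic β-dicarbonyl product should pull all equilibria forward.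

Step 7
Reactants: 12 methyl 6-(2-Ar-ethyl)-2,4-dioxocyclohexane-1-carboxylate
Product: 14 5-(2-Ar-ethyl)cyclohexane-1,3-dione, via β-keto acid 13 (not isolated)
Conditions: 2 M NaOH, MeOH/H2O, reflux; then HCl (pH 1), 70 °C
Reagents that add atoms: none
Why: Saponification followed by acid-promoted decarboxylation of the β-keto acid is the standard finish of the dimedone-type synthesis, and aryl benzyl ethers should tolerate hot dilute base and brief warming in dilute acid.

Step 8
Reactants: 14 5-(2-Ar-ethyl)cyclohexane-1,3-dione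
Product: 15 3-methoxy-5-(2-Ar-ethyl)cyclohex-2-en-1-one (racemic)
Conditions: HC(OMe)3, p-TsOH (cat.), MeOH, rt
Reagents that add atoms: trimethyl orthoformate, COC(OC)OC; methanol, CO
Why: Acid-catalysed enol etherification of the vinylogous acid, with orthoformate as water scavenger, should give a single enol ether because the two carbonyls of 14 are related by a mirror plane; this is the step that makes one oxygen OMe and the other the future OH.

Step 9
Reactants: 15 3-methoxy-5-(2-Ar-ethyl)cyclohex-2-en-1-one; 16 4-(benzyloxy)benzaldehyde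
Product: 17 6-{[4-(benzyloxy)phenyl](hydroxy)methyl}-3-methoxy-5-(2-Ar-ethyl)cyclohex-2-en-1-one (mixture of racemic diastereomers)
Conditions: LDA, THF, −78 °C; then 16, −78 °C; aq. NH4Cl
Reagents that add atoms: none
Why: LDA deprotonates 3-alkoxy-enones kinetically at α′ (C6) and not at the vinylogous γ-position (Stork–Danheiser regiochemistry), and the lithium enolate should add to the non-enolizable aldehyde in a crossed aldol reaction; the three stereocentres are uncontrolled and are all erased in step 10.

Step 10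
Reactants: 17 aldol adduct
Product: 20 2-[4-(benzyloxy)benzyl]-3-(2-Ar-ethyl)-5-methoxyphenol, via mesylate 18 (not isolated), via arylidene dienone 19 (not isolated)
Conditions: MsCl, Et3N, THF, 0 °C; then t-BuOK, THF, 0 → 50 °C; aq. NH4Cl
Reagents that add atoms: methanesulfonyl chloride, CS(=O)(=O)Cl (kept only in intermediate 18, absent from 20)
Why: Mesylation and E1cB elimination give the cross-conjugated arylidene dienone, and tert-butoxide should then relay the exocyclic double bond into the ring by deprotonation at the allylic C5 and reprotonation at the benzylic carbon (base-mediated isoaromatization, as known for 2-arylidene-1-tetralones going to 2-benzyl-1-naphthols), the cyclohexadienone tautomerizing irreversibly to the phenoxide.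

Step 11
Reactants: 20 2-[4-(benzyloxy)benzyl]-3-(2-Ar-ethyl)-5-methoxyphenol
Product: 21 1-(benzyloxy)-2-[4-(benzyloxy)benzyl]-3-(2-Ar-ethyl)-5-methoxybenzene
Conditions: BnBr, K2CO3, DMF, 40 °C
Reagents that add atoms: benzyl bromide, BrCc1ccccc1
Why: Williamson benzylation masks the new phenol so that an aryllithium can be used in step 13, and turns ring A into a resorcinol diether for a clean mono-bromination.

Step 12
Reactants: 21 1-(benzyloxy)-2-[4-(benzyloxy)benzyl]-3-(2-Ar-ethyl)-5-methoxybenzene
Product: 22 1-(benzyloxy)-2-[4-(benzyloxy)benzyl]-4-bromo-3-(2-Ar-ethyl)-5-methoxybenzene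
Conditions: NBS, CH2Cl2/MeCN, −20 → 0 °C, dark
Reagents that add atoms: N-bromosuccinimide, O=C1CCC(=O)N1Br
Why: Electrophilic aromatic bromination should occur on ring A, the only ring with two mutually reinforcing alkoxy groups, at C4 (para to OBn, between OMe and the bridge) rather than at C6 between the two oxygens, as 3,5-dimethoxytoluene brominates next to its methyl group; the mono-alkoxy rings are far less reactive.

Step 13
Reactants: 22 aryl bromide; 16 4-(benzyloxy)benzaldehyde
Product: 24 [4-(benzyloxy)phenyl]{4-(benzyloxy)-3-[4-(benzyloxy)benzyl]-2-(2-Ar-ethyl)-6-methoxyphenyl}methanol (racemic), via aryllithium 23 (not isolated)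
Conditions: n-BuLi, THF, −78 °C; then 16, −78 → −40 °C; aq. NH4Cl
Reagents that add atoms: n-butyllithium, [Li]CCCC (lithium kept only in intermediate 23, absent from 24)
Why: Bromine–lithium exchange at −78 °C should outrun benzylic deprotonation and Wittig rearrangement of the benzyl ethers, and the ortho-methoxy-stabilized aryllithium adds 1,2 to the aldehyde; the carbinol centre is racemic and is removed in step 14.

Step 14
Reactants: 24 diaryl carbinol
Product: 25 2,4-bis(4-hydroxybenzyl)-3-{2-[2-hydroxy-5-(4-hydroxybenzyl)phenyl]ethyl}-5-methoxyphenol (target, achiral)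
Conditions: H2 (1 atm), Pd(OH)2/C, EtOAc/EtOH, AcOH (cat.), rt
Reagents that add atoms: none
Why: Catalytic hydrogenolysis should cleave the five O-benzyl ethers and, in the same operation, the doubly benzylic electron-rich carbinol C–O bond, while the diarylmethane C–C bonds, the methyl ether and the arenes are inert at 1 atm; only weak acid is used so that the carbinol is not ionized to a free cation.

Compound list
1 | 4-hydroxy-3-iodobenzaldehyde | O=Cc1ccc(O)c(I)c1 | starting material
2 | 4-(benzyloxy)-3-iodobenzaldehyde | O=Cc1ccc(OCc2ccccc2)c(I)c1 | intermediate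
3 | 4-(benzyloxy)phenylmagnesium bromide (THF solution) | Br[Mg]c1ccc(OCc2ccccc2)cc1 | starting material
4 | [4-(benzyloxy)-3-iodophenyl][4-(benzyloxy)phenyl]methanol (racemic) | OC(c1ccc(OCc2ccccc2)cc1)c1ccc(OCc2ccccc2)c(I)c1 | intermediate
5 | 1-(benzyloxy)-4-[4-(benzyloxy)benzyl]-2-iodobenzene | Ic1cc(Cc2ccc(OCc3ccccc3)cc2)ccc1OCc1ccccc1 | intermediate
6 | allyl alcohol (prop-2-en-1-ol) | C=CCO | starting material
7 | 3-{2-(benzyloxy)-5-[4-(benzyloxy)benzyl]phenyl}propanal | O=CCCc1cc(Cc2ccc(OCc3ccccc3)cc2)ccc1OCc1ccccc1 | intermediate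
8 | 1-(triphenylphosphoranylidene)propan-2-one | CC(=O)C=P(c1ccccc1)(c1ccccc1)c1ccccc1 | starting material
9 | (E)-6-{2-(benzyloxy)-5-[4-(benzyloxy)benzyl]phenyl}hex-3-en-2-one | CC(=O)/C=C/CCc1cc(Cc2ccc(OCc3ccccc3)cc2)ccc1OCc1ccccc1 | intermediate
10 | dimethyl malonate | COC(=O)CC(=O)OC | starting material
11 | dimethyl 2-(1-Ar-5-oxohexan-3-yl)malonate (racemic Michael adduct, not isolated) | COC(=O)C(C(=O)OC)C(CC(C)=O)CCc1cc(Cc2ccc(OCc3ccccc3)cc2)ccc1OCc1ccccc1 | intermediate
12 | methyl 6-(2-Ar-ethyl)-2,4-dioxocyclohexane-1-carboxylate (racemic, both centres later erased; largely enolized) | COC(=O)C1C(=O)CC(=O)CC1CCc1cc(Cc2ccc(OCc3ccccc3)cc2)ccc1OCc1ccccc1 | intermediate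
13 | 6-(2-Ar-ethyl)-2,4-dioxocyclohexane-1-carboxylic acid (not isolated) | OC(=O)C1C(=O)CC(=O)CC1CCc1cc(Cc2ccc(OCc3ccccc3)cc2)ccc1OCc1ccccc1 | intermediate
14 | 5-(2-Ar-ethyl)cyclohexane-1,3-dione (achiral) | O=C1CC(=O)CC(CCc2cc(Cc3ccc(OCc4ccccc4)cc3)ccc2OCc2ccccc2)C1 | intermediate
15 | 3-methoxy-5-(2-Ar-ethyl)cyclohex-2-en-1-one (racemic) | COC1=CC(=O)CC(CCc2cc(Cc3ccc(OCc4ccccc4)cc3)ccc2OCc2ccccc2)C1 | intermediate
16 | 4-(benzyloxy)benzaldehyde | O=Cc1ccc(OCc2ccccc2)cc1 | starting material
17 | 6-{[4-(benzyloxy)phenyl](hydroxy)methyl}-3-methoxy-5-(2-Ar-ethyl)cyclohex-2-en-1-one (diastereomer mixture, racemic) | COC1=CC(=O)C(C(O)c2ccc(OCc3ccccc3)cc2)C(CCc2cc(Cc3ccc(OCc4ccccc4)cc3)ccc2OCc2ccccc2)C1 | intermediate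
18 | [4-(benzyloxy)phenyl][4-methoxy-2-oxo-6-(2-Ar-ethyl)cyclohex-3-en-1-yl]methyl methanesulfonate (diastereomer mixture, not isolated) | COC1=CC(=O)C(C(OS(C)(=O)=O)c2ccc(OCc3ccccc3)cc2)C(CCc2cc(Cc3ccc(OCc4ccccc4)cc3)ccc2OCc2ccccc2)C1 | intermediate
19 | (E)-6-[4-(benzyloxy)benzylidene]-3-methoxy-5-(2-Ar-ethyl)cyclohex-2-en-1-one (racemic, not isolated) | COC1=CC(=O)/C(=C/c2ccc(OCc3ccccc3)cc2)C(CCc2cc(Cc3ccc(OCc4ccccc4)cc3)ccc2OCc2ccccc2)C1 | intermediate
20 | 2-[4-(benzyloxy)benzyl]-3-(2-Ar-ethyl)-5-methoxyphenol | COc1cc(O)c(Cc2ccc(OCc3ccccc3)cc2)c(CCc2cc(Cc3ccc(OCc4ccccc4)cc3)ccc2OCc2ccccc2)c1 | intermediate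
21 | 1-(benzyloxy)-2-[4-(benzyloxy)benzyl]-3-(2-Ar-ethyl)-5-methoxybenzene | COc1cc(OCc2ccccc2)c(Cc2ccc(OCc3ccccc3)cc2)c(CCc2cc(Cc3ccc(OCc4ccccc4)cc3)ccc2OCc2ccccc2)c1 | intermediate
22 | 1-(benzyloxy)-2-[4-(benzyloxy)benzyl]-4-bromo-3-(2-Ar-ethyl)-5-methoxybenzene | COc1cc(OCc2ccccc2)c(Cc2ccc(OCc3ccccc3)cc2)c(CCc2cc(Cc3ccc(OCc4ccccc4)cc3)ccc2OCc2ccccc2)c1Br | intermediate
23 | {4-(benzyloxy)-3-[4-(benzyloxy)benzyl]-2-(2-Ar-ethyl)-6-methoxyphenyl}lithium (not isolated) | COc1cc(OCc2ccccc2)c(Cc2ccc(OCc3ccccc3)cc2)c(CCc2cc(Cc3ccc(OCc4ccccc4)cc3)ccc2OCc2ccccc2)c1[Li] | intermediate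
24 | [4-(benzyloxy)phenyl]{4-(benzyloxy)-3-[4-(benzyloxy)benzyl]-2-(2-Ar-ethyl)-6-methoxyphenyl}methanol (racemic) | COc1cc(OCc2ccccc2)c(Cc2ccc(OCc3ccccc3)cc2)c(CCc2cc(Cc3ccc(OCc4ccccc4)cc3)ccc2OCc2ccccc2)c1C(O)c1ccc(OCc2ccccc2)cc1 | intermediate
25 | 2,4-bis(4-hydroxybenzyl)-3-{2-[2-hydroxy-5-(4-hydroxybenzyl)phenyl]ethyl}-5-methoxyphenol (achiral) | COc1cc(O)c(Cc2ccc(O)cc2)c(CCc2cc(Cc3ccc(O)cc3)ccc2O)c1Cc1ccc(O)cc1 | target

Total step count: 14. Longest linear sequence: 14 steps (1 → 25); the route is linear, with 3, 6, 8, 10 and 16 entering as purchased partners.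

Steps most likely to fail

Step 6 (key annulation). What may go wrong: reversal of the conjugate addition, or base-induced deconjugation and self-condensation of the methyl enone, may outpace ring closure. The fallback sets out from aldehyde 7 and moves the enolizable methyl ketone from the acceptor to the donor. Horner–Wadsworth–Emmons olefination of 7 with triethyl phosphonoacetate (NaH, THF) should give ethyl (E)-5-Ar-pent-2-enoate F1. Sodium ethyl acetoacetate in refluxing ethanol then adds to F1 to give diethyl 2-acetyl-3-(2-Ar-ethyl)pentanedioate F2 (not isolated), whose acetyl methyl group closes onto the distal ester to ethyl 6-(2-Ar-ethyl)-2,4-dioxocyclohexane-1-carboxylate F3. This is the classical crotonate/acetoacetate entry to dihydroresorcinols. Saponification of F3 gives the same β-keto acid, so the route is rejoined at 13 and hence at dione 14.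

Step 10 (elimination/isoaromatization cascade). What may go wrong: the prototropic relay may stall at the exocyclic dienone, or tert-butoxide may divert material by γ-deprotonation, conjugate addition and oligomerization. The fallback sets out from enol ether 15 and forms the benzylic bond at the saturated oxidation level, then oxidizes. Kinetic α′-alkylation (LDA, THF, −78 °C; 4-(benzyloxy)benzyl bromide) should give 6-[4-(benzyloxy)benzyl]-3-methoxy-5-(2-Ar-ethyl)cyclohex-2-en-1-one F4. A second α′-enolization and trapping with PhSeCl gives 6-[4-(benzyloxy)benzyl]-3-methoxy-6-(phenylselanyl)-5-(2-Ar-ethyl)cyclohex-2-en-1-one F5. Oxidation (H2O2, pyridine, CH2Cl2, 0 °C) gives the selenoxide F6 (not isolated), whose syn-elimination and enolization should deliver phenol 20, where the route is rejoined.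

Step 12 (site-selective bromination). What may go wrong: loss of site or ring selectivity, through attack at the carbon between the two oxygens, on a mono-alkoxy ring or at a benzylic CH2 by a radical path, or a second bromination. The fallback sets out from 21 and reverses the polarity of the later C–C bond formation. Vilsmeier–Haack formylation (POCl3, DMF, 0 → 60 °C; aq. NaOAc) uses a weaker, self-limiting electrophile known to substitute orcinol-type diethers next to the alkyl group. It should pass through the iminium salt {4-(benzyloxy)-3-[4-(benzyloxy)benzyl]-2-(2-Ar-ethyl)-6-methoxybenzylidene}dimethylammonium chloride F7 (not isolated) to 4-(benzyloxy)-3-[4-(benzyloxy)benzyl]-2-(2-Ar-ethyl)-6-methoxybenzaldehyde F8. Addition of Grignard reagent 3 to F8 gives carbinol 24, where the route is rejoined, so steps 12 and 13 are both bypassed.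

Further compounds
F1 | step 6 | ethyl (E)-5-{2-(benzyloxy)-5-[4-(benzyloxy)benzyl]phenyl}pent-2-enoate | CCOC(=O)/C=C/CCc1cc(Cc2ccc(OCc3ccccc3)cc2)ccc1OCc1ccccc1
F2 | step 6 | diethyl 2-acetyl-3-(2-Ar-ethyl)pentanedioate (not isolated) | CCOC(=O)CC(CCc1cc(Cc2ccc(OCc3ccccc3)cc2)ccc1OCc1ccccc1)C(C(C)=O)C(=O)OCC
F3 | step 6 | ethyl 6-(2-Ar-ethyl)-2,4-dioxocyclohexane-1-carboxylate (racemic) | CCOC(=O)C1C(=O)CC(=O)CC1CCc1cc(Cc2ccc(OCc3ccccc3)cc2)ccc1OCc1ccccc1
F4 | step 10 | 6-[4-(benzyloxy)benzyl]-3-methoxy-5-(2-Ar-ethyl)cyclohex-2-en-1-one (racemic, mainly trans) | COC1=CC(=O)C(Cc2ccc(OCc3ccccc3)cc2)C(CCc2cc(Cc3ccc(OCc4ccccc4)cc3)ccc2OCc2ccccc2)C1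
F5 | step 10 | 6-[4-(benzyloxy)benzyl]-3-methoxy-6-(phenylselanyl)-5-(2-Ar-ethyl)cyclohex-2-en-1-one (racemic) | COC1=CC(=O)C(Cc2ccc(OCc3ccccc3)cc2)([Se]c2ccccc2)C(CCc2cc(Cc3ccc(OCc4ccccc4)cc3)ccc2OCc2ccccc2)C1
F6 | step 10 | 6-[4-(benzyloxy)benzyl]-3-methoxy-6-(phenylseleninyl)-5-(2-Ar-ethyl)cyclohex-2-en-1-one (not isolated) | COC1=CC(=O)C(Cc2ccc(OCc3ccccc3)cc2)([Se](=O)c2ccccc2)C(CCc2cc(Cc3ccc(OCc4ccccc4)cc3)ccc2OCc2ccccc2)C1
F7 | step 12 | {4-(benzyloxy)-3-[4-(benzyloxy)benzyl]-2-(2-Ar-ethyl)-6-methoxybenzylidene}dimethylammonium chloride (not isolated) | COc1cc(OCc2ccccc2)c(Cc2ccc(OCc3ccccc3)cc2)c(CCc2cc(Cc3ccc(OCc4ccccc4)cc3)ccc2OCc2ccccc2)c1C=[N+](C)C.[Cl-]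
F8 | step 12 | 4-(benzyloxy)-3-[4-(benzyloxy)benzyl]-2-(2-Ar-ethyl)-6-methoxybenzaldehyde | COc1cc(OCc2ccccc2)c(Cc2ccc(OCc3ccccc3)cc2)c(CCc2cc(Cc3ccc(OCc4ccccc4)cc3)ccc2OCc2ccccc2)c1C=O
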